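Readings and results come from a simulation on assumed constants; noise was put on by code.

Late in the green run the right-handed substrate has almost stopped feeding the left: it falls from 47.9 % to 43.0 % between 0.833 d and 2.50 d, then from 41.9 % to 40.5 % between 4.00 d and 6.00 d, while left-handed substrate still drains from 12.7 % to 6.7 %. The quick number you asked for can therefore be reckoned from 4.00 d on, treating left-handed substrate as a pseudo-first-order drain into left-handed product.

| setting | green | teal | grey | ash | oak |
|---|---|---|---|---|---|
| left-handed substrate | 20 mM | 20 mM | 40 mM | 20 mM | 20 mM |
| right-handed substrate | 20 mM | 20 mM | 40 mM | 20 mM | 20 mM |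
| coupling partner | 2.8 equiv | 4.4 equiv | 2 equiv | 2.00 equiv | 2.00 equiv |
| precatalyst | 0.17 mol% | 0.17 mol% | 0.17 mol% | 0.17 mol% | 0.17 mol% |
| remark | run made earlier | run made earlier | run made earlier |  |  |
| time |  |  |  | 10 d | 40 d |

| run | time / d | right-handed substrate / % | left-handed substrate / % | left-handed product / % |
|---|---|---|---|---|
| green | 0.833 | 47.9 | 34.7 | 17.1 |
| green | 1.67 | 45.4 | 25.6 | 27.7 |
| green | 2.50 | 43.0 | 19.4 | 35.7 |
| green | 3.00 | 43.0 | 16.9 | 39.4 |
| green | 4.00 | 41.9 | 12.7 | 44.7 |
| green | 5.00 | 41.2 | 9.3 | 48.3 |
| green | 6.00 | 40.5 | 6.7 | 50.9 |
| teal | 0.833 | 47.1 | 29.1 | 24.6 |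
| teal | 1.67 | 43.9 | 18.2 | 37.4 |
| teal | 2.50 | 40.8 | 11.8 | 46.0 |
| teal | 3.00 | 40.0 | 9.2 | 49.2 |
| teal | 4.00 | 38.6 | 5.6 | 53.5 |
| teal | 5.00 | 38.5 | 3.7 | 56.3 |
| teal | 6.00 | 37.6 | 1.8 | 57.1 |
| grey | 0.500 | 48.5 | 37.2 | 14.9 |
| grey | 0.833 | 45.8 | 31.9 | 21.3 |
| grey | 1.67 | 42.3 | 23.2 | 34.1 |
| grey | 3.00 | 39.1 | 14.4 | 44.5 |
| grey | 6.00 | 36.6 | 6.2 | 55.2 |

(scatter of a reading: 0.3 percentage points)

- coupling partner is single-handed; left-handed substrate and right-handed substrate are mirror images of each other, charged as a racemate, each of them at the stated concentration
- an excess is the difference of the two amounts in percent of their sum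
- an excess is below zero if the other one leads
- the handed part of coupling partner does not stay in what it makes, so the products of the two hands are mirror images too

1. the flask that ends with the higher excess of right-handed substrate over left-handed substrate among what is left of the two, or "neither" when 2 percentage points or less lies between them (ash / oak / neither)
2. excess of right-handed substrate over left-handed substrate among what is left of the two at the end, ash
3. excess of right-handed substrate over left-handed substrate among what is left of the two at the end, oak

The late rates over that same window are, for green and teal: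

k(green) = 0.320 d⁻¹, k(teal) = 0.567 d⁻¹

Taken in a straight line with the charge of coupling partner, they give ash and oak a rate, and from it the late half-life, the time in which left-handed substrate halves after the handover at the given charge of coupling partner:

k = 0.196 d⁻¹, late half-life = 3.54 d

The left-handed fraction at 4.00 d is carried across the charges as a straight line in its logarithm, the form that goes with a first-order drain, and the right-handed substrate, taken in a plain straight line in the charge, is held at its extrapolated late level:

left-handed substrate at handover = 19.1 %, right-handed substrate = 42.0 %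

ash: left-handed substrate = 5.90 %, excess = 75.3 %

oak: left-handed substrate = 0.0166 %, excess = 99.9 %

The forecast, your hunch, names oak with 72 % for ash and 93 % for oak, adding “A residual trickle of inversion would cap this.”, and the reckoning here has the same order but parts from it on oak.

The flasks give oak, with 75.0 % for ash and 99.7 % for oak.

    precatalyst ⇌ racemization catalyst (K = 3.00, k = 0.0747 h⁻¹)
    2 racemization catalyst → spent catalyst A (k = 14800 M⁻¹ h⁻¹)
    coupling partner + right-handed substrate → right-handed product (k = 0.00662 M⁻¹ h⁻¹)
    coupling partner + left-handed substrate → left-handed product (k = 0.388 M⁻¹ h⁻¹)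
    racemization catalyst → spent catalyst B (k = 0.0414 h⁻¹)
    left-handed substrate + racemization catalyst ⇌ right-handed substrate + racemization catalyst, rate k6*[racemization catalyst]*[left-handed substrate] forward; the back reaction follows from the equilibrium constant (k = 2240 M⁻¹ h⁻¹)

In ash at 10.0 d, coupling uses left-handed substrate 510 times as fast as its forward inversion does, and the relaxation half-life of the inversion, 987 d, is long against the 10 d of the run, while the coupling half-life stands at 3.9 d beside the late half-life of 3.54 d. The neighbour flask with 5.00 equiv of coupling partner gets a late half-life of 1.05 d by the same line, and it ends with 0.132 % left-handed substrate at an excess of 99.2 %.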